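Readings and results were generated by integration with made-up constants, noise included.

The racemate cannot be converted past the point where Rgt is paid out, at one Rgt per product molecule as I take it, so when you repeat grey, amber and green, watch Rgt before you watch Cat.

| flask | Sbt | Sbt2 | Rgt | Cat | remark | time |
|---|---|---|---|---|---|---|
| alpha | 0.30 M | 0.30 M | 0.22 M | 0.030 mM | run made earlier |  |
| eta | 0.20 M | 0.20 M | 0.44 M | 0.030 mM | run made earlier |  |
| grey | 0.20 M | 0.20 M | 0.220 M | 0.030 mM |  | 30 h |
| amber | 0.20 M | 0.20 M | 0.220 M | 0.060 mM |  | 30 h |
| green | 0.20 M | 0.20 M | 0.220 M | 0.12 mM |  | 30 h |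

| run | time / h | Tgt / % |
|---|---|---|
| alpha | 2.50 | 8.2 |
| alpha | 5.00 | 12.6 |
| alpha | 8.00 | 16.8 |
| alpha | 10.0 | 17.2 |
| eta | 1.33 | 8.6 |
| eta | 4.00 | 22.2 |
| eta | 6.00 | 29.0 |
| eta | 10.0 | 35.9 |

(each reading ± 1 percentage point)

- amount of Tgt at the end, in percent of the Sbt and Sbt2 together charged for grey, amber, green, in this order
- the course of these numbers from the first flask to the last (rises all the way / falls all the way / rises, then falls / hardly changes / falls, then rises)

- Cat is single-handed; Sbt and Sbt2 are mirror images of each other, charged as a racemate, each of them at the stated concentration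
- "hardly changes" means that all values lie within two and a half points (for a concentration: within two and a half percent of the largest)
- no earlier run changes the charge of Cat; that part of a forecast is a guess

Fold the charges into one number: 55.0 % is the Rgt budget, the charged Rgt over the charged Sbt and Sbt2 together, which says what fraction of the racemate Rgt can pay for. It lies below the whole, so Rgt is the limiting reagent. The zero of the scale is a catalyst blind to handedness, which shares the budget equally between the two enantiomers, so that Tgt gets 27.5 %; any real preference of Cat shows as a distance from that line.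

Alpha tests the rule. Its budget is 36.7 %, the equal share for Tgt is 18.3 %, and its last readings are 16.8 % and 17.2 %, the latter about one scatter below the line. So alpha is near its line at 10.0 h, but whether it has stopped cannot be read, and neither can any tilt between the enantiomers. Eta shows its edge: Rgt exceeds the racemate, the budget is 110 %, and the readings still climb from 29.0 % to 35.9 %, so there time counts.

Alpha came near its line within 10.0 h, and your flasks run 30 h. I therefore expect all three near 27.5 %, with more Cat arriving sooner, though that part is a guess.

The forecast gave 32 %, 35 % and 37 %, above my line, with the course rises all the way: “the yield rises towards the ceiling”.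

The flasks give 28.9 %, 29.3 % and 29.3 %: hardly changes.

    Cat + Sbt ⇌ Cat.Sbt (K = 2.40 M⁻¹, k = 280 M⁻¹ min⁻¹)
    Cat + Sbt2 ⇌ Cat.Sbt2 (K = 4.30 M⁻¹, k = 5800 M⁻¹ min⁻¹)
    Rgt + Cat.Sbt → Cat + Tgt (k = 360 M⁻¹ min⁻¹)
    Rgt + Cat.Sbt2 → Cat + Tgt2 (k = 130 M⁻¹ min⁻¹)

Grey ends 1.4 percentage points above the line, and its Tgt and Tgt2 together make 54.4 % against the budget of 55.0 %, with 1.1 % of its Rgt left at 30.0 h. The main reason grey gets that far is the reverse step from Cat.Sbt2 to Cat + Sbt2; Cat.Sbt2 holds 26.0 % of the catalyst at 30.0 h. Without that reverse step, grey ends at 4.90 % of Tgt instead of 28.9 %.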